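All constants are assumed.

I read each flask at 10 h, and I want to know what fraction of the charged substrate has become product by then, and how that fraction moves as the charge of capture agent grows.

all flasks: substrate 0.050 M; time 10 h
- elm: capture agent 0.0150 M
- oak: capture agent 0.0250 M
- alder: capture agent 0.0300 M

    substrate → intermediate A (k1 = 0.442 h⁻¹)
    substrate ⇌ intermediate B (K2 = 1.0, k2 = 0.386 h⁻¹)
    intermediate A ⇌ intermediate C (K3 = 0.66, k3 = 0.0822 h⁻¹)
    intermediate C ⇌ product (K4 = 12, k4 = 0.00895 h⁻¹)
    capture agent + intermediate A → trapped intermediate (k5 = 0.370 M⁻¹ h⁻¹)

- [product] at the end for elm, oak, alder, in this order
- the course of these numbers from the first flask to the last (hardly changes / rises, then falls / falls all the way / rises all the way / falls, then rises)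

- "hardly changes" means that all values lie within two and a half points (for a concentration: within two and a half percent of the largest)
- run time (elm): 10 h

A first-order loss multiplies a population by an exponential, so its logarithm falls in a straight line, and I reckon in logarithms. Capture agent is a loss of this kind for intermediate A: held at its charge, it gives a pseudo-first-order constant, k5 times the agent's concentration, of 0.00555 h⁻¹ in elm, 0.00925 h⁻¹ in oak and 0.0111 h⁻¹ in alder. In elm this means a half-life of intermediate A by this step alone of 120 h, far longer than the run, so the loss is gentle.

But how long is product-bound material exposed to it? Product comes from intermediate C, whose relaxation with product takes 71.5 h, long against the run, so I ignore the way back. The final product fraction is then k4 times the time integral of intermediate C. Setting aside the return of intermediate C to intermediate A, whatever crosses to intermediate C at time s has the remaining time to yield product. That weight falls in a straight line to zero at the end, and if the crossing runs at a steady rate, the centroid of such a triangle lies at 3.33 h, a third of the way along.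

For elm I get 1.85% as the bite, the estimated fractional loss of product to the trap: the pseudo-first-order constant times a third of the run. It is 3.08% for oak and 3.70% for alder. In this estimate I let intermediate A stand from the start and hold the agent at its charge. My hand reckoning gives no level, but it gives the spread: elm to alder differs by 1.85%, less than the margin of 2.5 percent. I commit to a row that hardly changes.

The forecast gives 5.520 × 10⁻⁴ M, 5.460 × 10⁻⁴ M and 5.430 × 10⁻⁴ M, and calls the course hardly changes, saying: “Trapping takes only about 1.6% off between the first and last flask, which is within 2.5%, so the row hardly changes.” My spread is larger than its 1.6 percent.

The simulation gives 5.51 × 10⁻⁴ M, 5.46 × 10⁻⁴ M and 5.43 × 10⁻⁴ M, which is 1.10%, 1.09% and 1.09% of the charge, and the course is hardly changes.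

In elm at 10.0 h, intermediate A passes forward to intermediate C 16 times as fast as it passes to trapped intermediate, and elm holds 2.61% of its charge as trapped intermediate, while my bite for elm is 1.85%. The bite for oak, 3.08%, lies between that of elm and the 3.70% of alder, and at 10.0 h the trapped intermediate in oak stands at 4.30% of the charge against 1.09% as product.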